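The time of reading, 25 s, serves as the yardstick: each process is placed by how many decades, factors of 10, its half-life lies below that time.

| setting | grey | green | violet |
|---|---|---|---|
| starting material | 46 mM | 46 mM | 46 mM |
| time | 25 s | 25 s | 25 s |
| remark | at 130 °C until 20 s, from then on at 100 °C |  |  |
| temperature |  | 130 °C | 100 °C |

    starting material ⇌ target (K1 = 1.9, k1 = 0.066 s⁻¹, Ea1 = 102 kJ mol⁻¹, ΔH1 = −27.0 kJ mol⁻¹)
    starting material ⇌ isomer of the product (K2 = 2.3, k2 = 0.025 s⁻¹, Ea2 = 103 kJ mol⁻¹, ΔH2 = −22.0 kJ mol⁻¹)
    starting material ⇌ third isomer (K3 = 0.32, k3 = 0.098 s⁻¹, Ea3 = 109 kJ mol⁻¹, ΔH3 = −40.0 kJ mol⁻¹)
    starting material → decomposition product (k4 = 4.2 × 10⁻⁵ s⁻¹, Ea4 = 121 kJ mol⁻¹)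
    starting material ⇌ dormant form (K5 = 8.2, k5 = 0.018 s⁻¹, Ea5 = 95.0 kJ mol⁻¹, ΔH5 = −23.0 kJ mol⁻¹)
    starting material + target ⇌ idle adduct, settled at all times (K6 = 16 M⁻¹, ΔH6 = 50.0 kJ mol⁻¹)
    (constants at 100 °C)

- percentages count the starting material that a species holds: one idle adduct counts as two
- target is meant together with its idle adduct
- constants are those at 100 °C; use the activation energies and enthalpies for any other temperature
- in an amount of target, one idle adduct counts as one target

- the flask that comes out highest in amount of target, in percent of the starting material charged, or "all alike" when all lie within 1.5 percentage points (grey / green / violet / all alike)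
- target at the end, in percent of the starting material charged, grey
- target at the end, in percent of the starting material charged, green
- target at the end, in percent of the starting material charged, violet

Take green first. The balances with starting material, each by its own step, have half-lives lying 2.65 decades below the reading time for the third isomer, 1.74 for target, 1.27 for the isomer of the product and 0.885 for the dormant form. The third isomer balances faster than target, target faster than the isomer of the product, and that isomer faster than the dormant form. So green soon holds one pool of starting material, target and the two isomers, because the half-life of target is short against the reading time.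

In this reckoning, with [starting material] as unit, target weighs 0.994 at the hot temperature, and the whole pool weighs 3.47. Target therefore holds 28.6 % of the pool. The dormant form has a larger constant at the reference temperature than target and the two isomers, which marks it as the thermodynamic product. At the hot temperature its constant is 4.72 and its rate constant 0.176 s⁻¹. Forward flow sees only the starting material in the pool, so the pool relaxes at 0.0878 s⁻¹. This gives 26.2 s: the decade time of the drain, in which the distance of the dormant form from its balance falls by a factor of 10.

Green's reading lies 0.954 decades along. The dormant form's balance share is 57.6 %, so 48.8 % of the charge stays in the pool, and target comes to 14.0 %, idle adduct not counted. Grey follows green up to 20 s, with 52.3 % in the pool. Taking that pool at target's share for 100 °C, 34.4 %, gives 18.0 %.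

Violet has a different ladder. The isomer of the product has a half-life of 19.3 s, just 0.112 decades below the reading time, so here it counts as drain too. Starting material, target and third isomer form the pool, target's share is 59.0 %, and the decade time is 172 s, longer than green's. The pool keeps 71.6 %, and target has filled to 91.9 % of its share. That gives 38.8 %, and the ranking puts violet on top.

The forecast also names violet, with grey 19.3 %, green 16.9 % and violet 37 %. Its ground for the hot flasks: "The dormant form then drains this pool". Its grey and green figures stand above this reckoning, its violet figure below.

The simulation puts violet highest, with grey 19.7 %, green 17.1 % and violet 37.1 %, so the forecast stands. The grey answer shifts by 5 points at a reading time of 8.11 s, and also, with the time held, at a charge of 147 mM. Green's dormant form stands at 45.6 % after 25.0 s and 52.9 % after 250 s, a remaining distance of 13.6 %; the decade time gives 11.1 %.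

Now green read at 10 s: that is 0.382 decades, and the decade time gives target 19.0 %. The computed value is 23.0 %.

All constants were set for the occasion, and the outcome is calculated.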